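**Plan**
Ring B is the arene of the propanoate half (C1 bears the CH2CH2CO2 chain, C3 and C4 the methoxy groups); ring A is the arene of the propanol half.
Retrosynthesis: ring B is taken back to its 1,4-dihydro form and cut at the ring bonds C1–C2 and C5–C6; the ester C–O bond is cut second.
Enabling feature: C2 to C5 of ring B carry H, OMe, OMe, H, the pattern of 2,3-dimethoxybuta-1,3-diene, and C1 (chain) with C6 (H) corresponds to a terminal alkyne.
Forward: the diene is made from butane-2,3-dione, the alkyne ester by esterification with ring A already in the alcohol, then a cobalt-catalysed [4+2] closes ring B as a cyclohexa-1,4-diene and DDQ aromatises it.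
Stereochemistry: the target has no stereocentre and no stereogenic double bond, so nothing has to be set or preserved.

Key step: step 4

**Route**

Step 1
Reactants: 1 butane-2,3-dione
Product: 3 2,2,3,3-tetramethoxybutane, via 3,3-dimethoxybutan-2-one 2 (not isolated)
Conditions: HC(OMe)3 (2.5 equiv), MeOH, cat. H2SO4, reflux; NaOMe quench, distil
Reagents that add atoms: trimethyl orthoformate, COC(OC)OC; methanol, CO
Why: Acid-catalysed ketalisation of both carbonyl groups, driven to completion by the orthoformate as water scavenger, is the standard way to this bis-ketal.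

Step 2
Reactants: 3 2,2,3,3-tetramethoxybutane
Product: 5 2,3-dimethoxybuta-1,3-diene, via 2,3,3-trimethoxybut-1-ene 4 (not isolated)
Conditions: cat. NH4H2PO4, cat. quinoline, neat, 160–190 °C, slow distillation of MeOH then diene; redistil from K2CO3, store cold
Reagents that add atoms: none
Why: Acid-catalysed thermal elimination of methanol from a dimethyl ketal (ketal cracking) should occur at each ketal in turn, pulled forward by distilling off methanol, with quinoline buffering the acid so the diene does not polymerise.

Step 3
Reactants: 6 pent-4-ynoic acid; 7 3-(3,4-dimethoxyphenyl)propan-1-ol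
Product: 8 3-(3,4-dimethoxyphenyl)propyl pent-4-ynoate
Conditions: DCC (1.1 equiv), DMAP (0.1 equiv), CH2Cl2, 0 °C to rt
Reagents that add atoms: none
Why: Steglich esterification, in which DCC activates the acid as its O-acylisourea and DMAP relays the acyl group to the unhindered primary alcohol, should leave the terminal alkyne and the aryl ethers untouched.

Step 4
Reactants: 5 2,3-dimethoxybuta-1,3-diene; 8 3-(3,4-dimethoxyphenyl)propyl pent-4-ynoate
Product: 9 3-(3,4-dimethoxyphenyl)propyl 3-(4,5-dimethoxycyclohexa-1,4-dien-1-yl)propanoate
Conditions: CoBr2(dppe) (10 mol %), Zn powder (20 mol %), dry ZnI2 (20 mol %), CH2Cl2, rt, diene 5 in twofold excess, slow addition of 8; filter through Et3N-deactivated silica, strip surplus diene in vacuo, use crude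
Reagents that add atoms: none
Why: Zinc reduces CoBr2(dppe) to monovalent cobalt and ZnI2 removes halide, so the s-cis diene 5 and the alkyne 8 bind side by side; oxidative coupling then forms the first C–C bond and a cobaltacycle of trivalent cobalt, and reductive elimination forms the second bond and releases the 1,4-diene. The closest known reaction type is the cobalt-catalysed neutral Diels–Alder reaction of unactivated terminal alkynes with 2-substituted and 2,3-disubstituted buta-1,3-dienes, 2-silyloxy dienes included, of which the dimethoxy diene is a further member. The six-membered carbocycle of ring B closes by intermolecular [4+2] union of the four diene carbons (C2 to C5) with the two alkyne carbons (C1 and C6), one diene molecule per alkyne molecule, the new bonds being C1–C2 and C5–C6. No stereocentre arises, since every ring carbon of the product is sp2 or CH2. Regioselectivity is not in question because the diene is symmetric about its central bond; what is needed is cross-cycloaddition in preference to alkyne cyclotrimerisation and diene decomposition, which the chelating diphosphine, the excess of diene and slow addition of 8 should secure. A thermal Diels–Alder reaction would not engage this unactivated alkyne, and the ester and ring A should be spectators under these neutral conditions.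

Step 5
Reactants: 9 3-(3,4-dimethoxyphenyl)propyl 3-(4,5-dimethoxycyclohexa-1,4-dien-1-yl)propanoate
Product: 10 3-(3,4-dimethoxyphenyl)propyl 3-(3,4-dimethoxyphenyl)propanoate
Conditions: DDQ (1.05 equiv), dry toluene, 0 °C to rt; filter, wash with aq. NaHCO3
Reagents that add atoms: none
Why: DDQ dehydrogenation, in which hydride abstraction from a doubly allylic ring CH2 gives a methoxy-stabilised cyclohexadienyl cation that loses a proton to the arene, should be much faster than benzylic oxidation next to the veratrole rings, so one equivalent is enough.

**Compound list**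

1 | butane-2,3-dione | CC(=O)C(C)=O | starting material
2 | 3,3-dimethoxybutan-2-one | CC(=O)C(C)(OC)OC | intermediate (not isolated)
3 | 2,2,3,3-tetramethoxybutane | COC(C)(OC)C(C)(OC)OC | intermediate
4 | 2,3,3-trimethoxybut-1-ene | C=C(OC)C(C)(OC)OC | intermediate (not isolated)
5 | 2,3-dimethoxybuta-1,3-diene | COC(=C)C(=C)OC | intermediate
6 | pent-4-ynoic acid | C#CCCC(=O)O | starting material
7 | 3-(3,4-dimethoxyphenyl)propan-1-ol | COc1ccc(CCCO)cc1OC | starting material
8 | 3-(3,4-dimethoxyphenyl)propyl pent-4-ynoate | C#CCCC(=O)OCCCc1ccc(OC)c(OC)c1 | intermediate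
9 | 3-(3,4-dimethoxyphenyl)propyl 3-(4,5-dimethoxycyclohexa-1,4-dien-1-yl)propanoate | COC1=C(OC)CC(CCC(=O)OCCCc2ccc(OC)c(OC)c2)=CC1 | intermediate
10 | 3-(3,4-dimethoxyphenyl)propyl 3-(3,4-dimethoxyphenyl)propanoate | COc1ccc(CCCOC(=O)CCc2ccc(OC)c(OC)c2)cc1OC | target

**Step count**
Total: 5 steps. Longest linear sequence: 4 steps (steps 1, 2, 4, 5, from 1 through 3, 5 and 9 to 10); the alkyne ester branch contributes step 3.

**Steps most likely to fail**

Step 4. The alkyne may be consumed by cobalt-mediated cyclotrimerisation faster than it undergoes cross-cycloaddition. The electron-rich bis-enol-ether diene may also be lost to cationic oligomerisation at the Lewis-acidic ZnI2, or to hydrolysis by traces of moisture, before it reaches the metal. The fallback gives up ring construction and joins a ready-made ring B to the chain by cross-coupling; it sets out from 7 and returns at 10. Alcohol 7 would be esterified with acrylic acid (DCC, DMAP, CH2Cl2) to 3-(3,4-dimethoxyphenyl)propyl prop-2-enoate F1. A Heck reaction of this acrylate with 4-bromo-1,2-dimethoxybenzene (Pd(OAc)2, P(o-tol)3, NaOAc, DMF, 110 °C) should give 3-(3,4-dimethoxyphenyl)propyl (E)-3-(3,4-dimethoxyphenyl)prop-2-enoate F2. Hydrogenation of the alkene (H2, Pd/C, EtOAc) then gives 10.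

Step 2. The elimination may stop at the mono-enol ether, or the diene may polymerise or be hydrolysed during the hot, mildly acidic distillation. The fallback replaces the diene by a silyl surrogate made by soft enolisation and so avoids ketal cracking; it sets out from 1 and returns at 10. Dione 1 with TMSOTf and Et3N in Et2O at 0 °C should give 2,3-bis(trimethylsilyloxy)buta-1,3-diene F3. Cycloaddition of this diene with 8 under the conditions of step 4 should give 3-(3,4-dimethoxyphenyl)propyl 3-[4,5-bis(trimethylsilyloxy)cyclohexa-1,4-dien-1-yl]propanoate F4. DDQ (1.0 equiv, dry toluene) would aromatise it to 3-(3,4-dimethoxyphenyl)propyl 3-[3,4-bis(trimethylsilyloxy)phenyl]propanoate F5. One-pot desilylation and O-methylation (CsF, MeI, DMF, rt) then gives 10 without a free catechol being exposed to oxidant.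

Step 5. Hydride abstraction may not stay confined to the dihydro ring: surplus quinone could dehydrogenate the benzylic positions next to the two electron-rich arenes, and charge-transfer adducts could hinder isolation. The fallback moves the oxidation ahead of the union with ring A; it sets out from 5 and returns at 10. Diene 5 and commercial methyl pent-4-ynoate under the conditions of step 4 should give methyl 3-(4,5-dimethoxycyclohexa-1,4-dien-1-yl)propanoate F6. DDQ, which can be used in excess here, would give methyl 3-(3,4-dimethoxyphenyl)propanoate F7, a simple distillable ester in which any over-oxidised material can be returned to the saturated chain by a hydrogenation polish over Pd/C. Saponification (LiOH, THF/H2O, then acidification) gives 3-(3,4-dimethoxyphenyl)propanoic acid F8. Steglich esterification of this acid with 7 (DCC, DMAP, CH2Cl2) gives 10.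

**Further compounds**
F1 | step 4 | 3-(3,4-dimethoxyphenyl)propyl prop-2-enoate | C=CC(=O)OCCCc1ccc(OC)c(OC)c1
F2 | step 4 | 3-(3,4-dimethoxyphenyl)propyl (E)-3-(3,4-dimethoxyphenyl)prop-2-enoate | COc1ccc(/C=C/C(=O)OCCCc2ccc(OC)c(OC)c2)cc1OC
F3 | step 2 | 2,3-bis(trimethylsilyloxy)buta-1,3-diene | C=C(O[Si](C)(C)C)C(=C)O[Si](C)(C)C
F4 | step 2 | 3-(3,4-dimethoxyphenyl)propyl 3-[4,5-bis(trimethylsilyloxy)cyclohexa-1,4-dien-1-yl]propanoate | C[Si](C)(C)OC1=C(O[Si](C)(C)C)CC(CCC(=O)OCCCc2ccc(OC)c(OC)c2)=CC1
F5 | step 2 | 3-(3,4-dimethoxyphenyl)propyl 3-[3,4-bis(trimethylsilyloxy)phenyl]propanoate | C[Si](C)(C)Oc1ccc(CCC(=O)OCCCc2ccc(OC)c(OC)c2)cc1O[Si](C)(C)C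
F6 | step 5 | methyl 3-(4,5-dimethoxycyclohexa-1,4-dien-1-yl)propanoate | COC(=O)CCC1=CCC(OC)=C(OC)C1
F7 | step 5 | methyl 3-(3,4-dimethoxyphenyl)propanoate | COC(=O)CCc1ccc(OC)c(OC)c1
F8 | step 5 | 3-(3,4-dimethoxyphenyl)propanoic acid | COc1ccc(CCC(=O)O)cc1OC
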